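**Retrosynthetic overview**
- Target ⇒ (−)-pinoresinol + prenyl bromide: mono-O-alkylation of one of the two homotopic phenols of the C2-symmetric bis-phenol, done last because a prenyl ether would not survive DDQ.
- (−)-Pinoresinol ⇒ (8S,8′S)-secoisolariciresinol: both tetrahydrofuran rings are closed in one operation by a double benzylic dehydrogenation/quinone-methide oxa-cyclisation (ring C7–O–C9′ first, then ring C7′–O–C9), which also sets C7 and C7′.
- Secoisolariciresinol ⇒ C2-symmetric 2,3-dibenzylsuccinyl bis-imide (global hydride reduction) ⇒ oxidative homocoupling of one N-acyl oxazolidinone enolate (C8–C8′ bond, both ring-fusion stereocentres from the auxiliary).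
- N-Acyl oxazolidinone ⇒ dihydroferulic acid + (R)-4-benzyloxazolidin-2-one, with pivaloyl chloride acting as both phenol mask and carboxyl activator.

Assumption: lignan numbering is used (C7/C7′ = ArCH–O, C8/C8′ = ring-fusion CH, C9/C9′ = CH2O); the target is the mono-O-prenyl ether of (−)-pinoresinol, (7R,7′R,8S,8′S).

**Route**

Step 1
Reactants: 1 3-(4-hydroxy-3-methoxyphenyl)propanoic acid (dihydroferulic acid); 2 (R)-4-benzyl-1,3-oxazolidin-2-one
Product: 4 (4R)-4-benzyl-3-{3-[3-methoxy-4-(pivaloyloxy)phenyl]propanoyl}-1,3-oxazolidin-2-one, via mixed pivalic anhydride 3 (not isolated)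
Conditions: PivCl (2.3 equiv), Et3N (3.5 equiv), THF, −20 → 0 °C; then 2 (1.0 equiv), LiCl, 0 °C → rt
Reagents that add atoms: pivaloyl chloride, CC(C)(C)C(=O)Cl
Why: PivCl acylates both the phenol and the carboxylate, and the LiCl-activated oxazolidinone then attacks the unhindered carbonyl of the mixed anhydride while the hindered aryl pivalate stays intact (mixed-anhydride N-acylation of an Evans auxiliary); no new stereocentre.

Step 2
Reactants: 4 (4R)-4-benzyl-3-{3-[3-methoxy-4-(pivaloyloxy)phenyl]propanoyl}-1,3-oxazolidin-2-one (2 equiv)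
Product: 6 (2S,3S)-1,4-bis[(4R)-4-benzyl-2-oxo-1,3-oxazolidin-3-yl]-2,3-bis[3-methoxy-4-(pivaloyloxy)benzyl]butane-1,4-dione, via lithium Z-enolate 5 (not isolated)
Conditions: LDA (1.05 equiv), THF, −78 °C; then TiCl4 (1.0 equiv), −78 → 0 °C
Reagents that add atoms: none
Why: Titanium-mediated oxidative enolate homocoupling: each Z-enolate forms the C8–C8′ bond on the face anti to the auxiliary benzyl group (same facial sense as Evans alkylation), so the (R)-auxiliary gives the C2-symmetric (S,S)-dimer; the hindered aryl pivalates tolerate LDA at −78 °C and the minor (R,S)-isomer is removed by chromatography.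

Step 3
Reactants: 6 (2S,3S)-bis-imide
Product: 7 (2S,3S)-2,3-bis(4-hydroxy-3-methoxybenzyl)butane-1,4-diol [(+)-secoisolariciresinol]
Conditions: LiAlH4 (6 equiv), THF, 0 °C → rt; then aq. Rochelle salt
Reagents that add atoms: none
Why: Hydride reduction converts both exocyclic imide carbonyls to primary alcohols (auxiliary released and recoverable) and cleaves both aryl pivalates to phenols, without touching C8/C8′.

Step 4
Reactants: 7 (2S,3S)-2,3-bis(4-hydroxy-3-methoxybenzyl)butane-1,4-diol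
Product: 11 (7R,7′R,8S,8′S)-pinoresinol [(−)-pinoresinol], via seco quinone methide 8 (not isolated), via (−)-lariciresinol 9 (not isolated), via lariciresinol quinone methide 10 (not isolated)
Conditions: DDQ (2.05 equiv, added over 1 h), 4 Å MS, 1,4-dioxane, 10 °C → rt
Reagents that add atoms: none
Why: Proposed new method: DDQ dehydrogenates a p-alkylphenol at C7 to a p-quinone methide, which the 9′-OH traps by 5-exo 1,6-oxa-Michael addition anti to the C8 CH2OH group (7,8-trans tetrahydrofuran), and a second DDQ equivalent repeats this at C7′ so that the cis-disposed 9-OH closes the cis-fused second ring with the aryl on the convex face, the same two quinone-methide closures that give pinoresinol in oxidative coniferyl alcohol coupling; closest known reactions are DDQ benzylic α-alkoxylation of 4-alkylphenols via quinone methides and DDQ-mediated oxidative cycloetherification of electron-rich benzylic positions.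

Step 5
Reactants: 11 (7R,7′R,8S,8′S)-pinoresinol
Product: 12 4-[(1R,3aS,4R,6aS)-4-{3-methoxy-4-[(3-methylbut-2-en-1-yl)oxy]phenyl}tetrahydro-1H,3H-furo[3,4-c]furan-1-yl]-2-methoxyphenol (target)
Conditions: prenyl bromide (1.0 equiv), K2CO3 (1.2 equiv), acetone, rt; unreacted 11 recycled
Reagents that add atoms: 1-bromo-3-methylbut-2-ene (prenyl bromide), CC(C)=CCBr
Why: Williamson etherification of a phenoxide; the two phenols of C2-symmetric 11 are homotopic, so mono-alkylation gives a single compound (statistical yield, bis-ether and 11 separable), and no stereocentre is touched.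

**Compound list**
1 | 3-(4-hydroxy-3-methoxyphenyl)propanoic acid (dihydroferulic acid) | COc1cc(CCC(=O)O)ccc1O | starting material
2 | (R)-4-benzyl-1,3-oxazolidin-2-one | O=C1N[C@H](Cc2ccccc2)CO1 | starting material
3 | 3-[3-methoxy-4-(pivaloyloxy)phenyl]propanoic pivalic anhydride | COc1cc(CCC(=O)OC(=O)C(C)(C)C)ccc1OC(=O)C(C)(C)C | intermediate (not isolated)
4 | (4R)-4-benzyl-3-{3-[3-methoxy-4-(pivaloyloxy)phenyl]propanoyl}-1,3-oxazolidin-2-one | COc1cc(CCC(=O)N2[C@H](Cc3ccccc3)COC2=O)ccc1OC(=O)C(C)(C)C | intermediate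
5 | lithium (Z)-enolate of 4 | COc1cc(C/C=C(\O[Li])N2[C@H](Cc3ccccc3)COC2=O)ccc1OC(=O)C(C)(C)C | intermediate (not isolated)
6 | (2S,3S)-1,4-bis[(4R)-4-benzyl-2-oxo-1,3-oxazolidin-3-yl]-2,3-bis[3-methoxy-4-(pivaloyloxy)benzyl]butane-1,4-dione | COc1cc(C[C@H](C(=O)N2[C@H](Cc3ccccc3)COC2=O)[C@H](Cc2ccc(OC(=O)C(C)(C)C)c(OC)c2)C(=O)N2[C@H](Cc3ccccc3)COC2=O)ccc1OC(=O)C(C)(C)C | intermediate
7 | (2S,3S)-2,3-bis(4-hydroxy-3-methoxybenzyl)butane-1,4-diol, (+)-secoisolariciresinol | COc1cc(C[C@H](CO)[C@@H](CO)Cc2ccc(O)c(OC)c2)ccc1O | intermediate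
8 | 4-[(2S,3S)-4-hydroxy-3-(4-hydroxy-3-methoxybenzyl)-2-(hydroxymethyl)butylidene]-2-methoxycyclohexa-2,5-dien-1-one (mono-p-quinone methide of 7) | COC1=CC(=C[C@H](CO)[C@@H](CO)Cc2ccc(O)c(OC)c2)C=CC1=O | intermediate (not isolated)
9 | 4-{[(3S,4S,5R)-5-(4-hydroxy-3-methoxyphenyl)-4-(hydroxymethyl)oxolan-3-yl]methyl}-2-methoxyphenol, (−)-lariciresinol (7R,8S,8′S) | COc1cc([C@@H]2OC[C@@H](Cc3ccc(O)c(OC)c3)[C@H]2CO)ccc1O | intermediate (not isolated)
10 | 4-{[(3S,4S,5R)-5-(4-hydroxy-3-methoxyphenyl)-4-(hydroxymethyl)oxolan-3-yl]methylidene}-2-methoxycyclohexa-2,5-dien-1-one (C7′ p-quinone methide of 9) | COc1cc([C@@H]2OC[C@@H](C=C3C=CC(=O)C(OC)=C3)[C@H]2CO)ccc1O | intermediate (not isolated)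
11 | 4,4′-[(1R,3aS,4R,6aS)-tetrahydro-1H,3H-furo[3,4-c]furan-1,4-diyl]bis(2-methoxyphenol), (−)-pinoresinol (7R,7′R,8S,8′S) | COc1cc([C@@H]2OC[C@@H]3[C@H]2CO[C@H]3c2ccc(O)c(OC)c2)ccc1O | intermediate
12 | 4-[(1R,3aS,4R,6aS)-4-{3-methoxy-4-[(3-methylbut-2-en-1-yl)oxy]phenyl}tetrahydro-1H,3H-furo[3,4-c]furan-1-yl]-2-methoxyphenol | COc1cc([C@@H]2OC[C@@H]3[C@H]2CO[C@H]3c2ccc(OCC=C(C)C)c(OC)c2)ccc1O | target

**Totals**
Total step count: 5. Longest linear sequence: 5 steps (1 → 4 → 6 → 7 → 11 → 12).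

**Three steps most likely to fail**

Step 4 (double DDQ cyclisation). The main risks are over-oxidation of the newly formed phenolic benzylic ether C–H bonds, tautomerisation of the quinone methides to styrenes, and Friedel–Crafts closure to an aryltetralin. The fallback separates oxidation from ring closure; it sets out from 7 and comes back at 11. Peracetylation of 7 (Ac2O, pyridine) gives (2S,3S)-2,3-bis(4-acetoxy-3-methoxybenzyl)butane-1,4-diyl diacetate F1. Wohl–Ziegler bromination (NBS 2.2 equiv, AIBN, PhCF3, 80 °C) gives the 7,7′-dibromide (2S,3S)-2,3-bis[(4-acetoxy-3-methoxyphenyl)bromomethyl]butane-1,4-diyl diacetate F2, as benzylic epimers that do not matter. LiOH in aqueous THF cleaves the aryl acetates; the phenoxides expel bromide by 1,6-elimination, the quinone methides take up water and the alkyl acetates are saponified, giving (2S,3S)-1,4-bis(4-hydroxy-3-methoxyphenyl)-2,3-bis(hydroxymethyl)butane-1,4-diol F3. Catalytic CSA in MeCN then ionises both p-hydroxybenzylic alcohols and closes both rings under thermodynamic control to 11, with no oxidant present alongside the product.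

Step 2 (oxidative homocoupling). The main risks are a low (S,S):(R,S) ratio, attack on the aryl pivalate and simple reprotonation. The fallback builds the C8–C8′ bond by two ionic alkylations; it sets out from 4 and comes back at 7.
- Evans alkylation of the sodium enolate of 4 (NaHMDS, THF, −78 °C) with tert-butyl bromoacetate gives (4R)-4-benzyl-3-{(2S)-4-tert-butoxy-2-[3-methoxy-4-(pivaloyloxy)benzyl]-4-oxobutanoyl}-1,3-oxazolidin-2-one F4.
- LiBH4/H2O (Et2O, 0 °C) removes the auxiliary to give tert-butyl (3S)-3-(hydroxymethyl)-4-[3-methoxy-4-(pivaloyloxy)phenyl]butanoate F5.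
- TFA closes F5 to (4S)-4-[3-methoxy-4-(pivaloyloxy)benzyl]dihydrofuran-2(3H)-one F6.
- The second arylmethyl unit comes from creosol (2-methoxy-4-methylphenol): PivCl/Et3N gives 2-methoxy-4-methylphenyl pivalate F7, and NBS/AIBN gives 4-(bromomethyl)-2-methoxyphenyl pivalate F8.
- Alkylation of the lithium enolate of F6 (LiHMDS, THF, −78 °C) with F8 occurs anti to the C4 substituent and gives the trans lactone (3S,4S)-3,4-bis[3-methoxy-4-(pivaloyloxy)benzyl]dihydrofuran-2(3H)-one F9.
- LiAlH4 reduces the lactone and both pivalates of F9 to 7.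

Step 1 (one-pot pivaloylation/N-acylation). The main risk is that the free phenol attacks the mixed anhydride and gives aryl ester oligomers. The fallback is a stepwise sequence with an isolated acid and a pre-formed acid chloride; it sets out from 1 and comes back at 4. Phenoxide-selective pivaloylation under Schotten–Baumann conditions (PivCl 1.1 equiv, aq. NaOH, THF, 0 °C) gives 3-[3-methoxy-4-(pivaloyloxy)phenyl]propanoic acid F10. Oxalyl chloride with catalytic DMF converts it to 3-[3-methoxy-4-(pivaloyloxy)phenyl]propanoyl chloride F11, which acylates N-lithiated 2 (n-BuLi, THF, −78 °C) to give 4.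

**Further compounds**
F1 | step 4 | (2S,3S)-2,3-bis(4-acetoxy-3-methoxybenzyl)butane-1,4-diyl diacetate | COc1cc(C[C@H](COC(C)=O)[C@@H](COC(C)=O)Cc2ccc(OC(C)=O)c(OC)c2)ccc1OC(C)=O
F2 | step 4 | (2S,3S)-2,3-bis[(4-acetoxy-3-methoxyphenyl)bromomethyl]butane-1,4-diyl diacetate (benzylic epimers) | COc1cc(C(Br)[C@H](COC(C)=O)[C@@H](COC(C)=O)C(Br)c2ccc(OC(C)=O)c(OC)c2)ccc1OC(C)=O
F3 | step 4 | (2S,3S)-1,4-bis(4-hydroxy-3-methoxyphenyl)-2,3-bis(hydroxymethyl)butane-1,4-diol (C1/C4 epimers) | COc1cc(C(O)[C@H](CO)[C@@H](CO)C(O)c2ccc(O)c(OC)c2)ccc1O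
F4 | step 2 | (4R)-4-benzyl-3-{(2S)-4-tert-butoxy-2-[3-methoxy-4-(pivaloyloxy)benzyl]-4-oxobutanoyl}-1,3-oxazolidin-2-one | COc1cc(C[C@@H](CC(=O)OC(C)(C)C)C(=O)N2[C@H](Cc3ccccc3)COC2=O)ccc1OC(=O)C(C)(C)C
F5 | step 2 | tert-butyl (3S)-3-(hydroxymethyl)-4-[3-methoxy-4-(pivaloyloxy)phenyl]butanoate | COc1cc(C[C@@H](CC(=O)OC(C)(C)C)CO)ccc1OC(=O)C(C)(C)C
F6 | step 2 | (4S)-4-[3-methoxy-4-(pivaloyloxy)benzyl]dihydrofuran-2(3H)-one | COc1cc(C[C@H]2CC(=O)OC2)ccc1OC(=O)C(C)(C)C
F7 | step 2 | 2-methoxy-4-methylphenyl pivalate | COc1cc(C)ccc1OC(=O)C(C)(C)C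
F8 | step 2 | 4-(bromomethyl)-2-methoxyphenyl pivalate | COc1cc(CBr)ccc1OC(=O)C(C)(C)C
F9 | step 2 | (3S,4S)-3,4-bis[3-methoxy-4-(pivaloyloxy)benzyl]dihydrofuran-2(3H)-one | COc1cc(C[C@H]2[C@H](Cc3ccc(OC(=O)C(C)(C)C)c(OC)c3)C(=O)OC2)ccc1OC(=O)C(C)(C)C
F10 | step 1 | 3-[3-methoxy-4-(pivaloyloxy)phenyl]propanoic acid | COc1cc(CCC(=O)O)ccc1OC(=O)C(C)(C)C
F11 | step 1 | 3-[3-methoxy-4-(pivaloyloxy)phenyl]propanoyl chloride | COc1cc(CCC(=O)Cl)ccc1OC(=O)C(C)(C)C
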